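**Retrosynthetic overview**
1. Target 34 ⇐ global desilylation of 33 ⇐ acylation of the C15 alcohol 28 with silyl-protected 4-hydroxytiglic acid 32.
2. Ten-membered ring (formed second) ⇐ C3–C4 closure of 25 by intramolecular alkylzinc/alkenyl iodide cross-coupling; both olefin geometries are fixed before ring closure.
3. Key C6–C7 bond ⇐ intermolecular zinc Barbier allylation of (Z)-β-iodoenal 5 (fragment A) with (S)-bromomethylbutenolide 21 (fragment B); this creates the α-methylene lactone and sets C6 and C7 from C8.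
4. 21 (lactone ring formed first, by acrylate ring-closing metathesis) ⇐ (S)-epichlorohydrin 6 via alkyne carboalumination; 5 ⇐ but-2-yne-1,4-diol 1 via hydroxyl-directed hydroalumination–iodination.

Assumption: atom labels C1–C15 in the comments follow germacrane numbering (lactone on O8, free hydroxyl on C6, ester on O15); the target is (3aS,4R,5E,9E,11aS) in cyclodeca[b]furanone numbering, with C3 and C6 cis across C4=C5.

**Fragment A**

Step 1
Reactants: 1 but-2-yne-1,4-diol
Product: 2 4-[(4-methoxybenzyl)oxy]but-2-yn-1-ol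
Conditions: NaH (1 equiv), 1 (3 equiv), 4-methoxybenzyl chloride (1 equiv), Bu4NI (cat.), THF/DMF, 0 °C → rt
Reagents that add atoms: 4-methoxybenzyl chloride, COc1ccc(CCl)cc1
Why: Williamson etherification of the mono-alkoxide; the excess of symmetrical diol suppresses bis-alkylation.

Step 2
Reactants: 2 4-[(4-methoxybenzyl)oxy]but-2-yn-1-ol
Product: 4 (Z)-3-iodo-4-[(4-methoxybenzyl)oxy]but-2-en-1-ol, via cyclic alkenylaluminate 3 (not isolated)
Conditions: NaAlH2(OCH2CH2OMe)2 (Red-Al), THF, 0 °C; then iodine, THF, −78 → 0 °C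
Reagents that add atoms: iodine, [I][I]
Why: Hydroxyl-directed trans-hydroalumination places aluminium on the distal alkyne carbon (C4) in a five-membered chelate, and iodinolysis with retention gives the Z-iodoalkene with iodine (the later C3 position) cis to C6.

Step 3
Reactants: 4 (Z)-3-iodo-4-[(4-methoxybenzyl)oxy]but-2-en-1-ol
Product: 5 (Z)-3-iodo-4-[(4-methoxybenzyl)oxy]but-2-enal
Conditions: activated MnO2 (15 equiv), CH2Cl2, rt, dark; used at once
Reagents that add atoms: none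
Why: Neutral allylic oxidation with MnO2 leaves the PMB ether, the carbon–iodine bond and the Z geometry intact.

**Fragment B**

Step 4
Reactants: 6 (S)-epichlorohydrin; 7 ethynyltrimethylsilane
Product: 9 (S)-1-chloro-5-(trimethylsilyl)pent-4-yn-2-ol, via lithium (trimethylsilyl)acetylide 8 (not isolated)
Conditions: 7, n-BuLi, THF, −78 °C; BF3·OEt2; then 6, −78 °C
Reagents that add atoms: none
Why: BF3-promoted epoxide opening by the acetylide (Yamaguchi–Hirao alkynylation) occurs at the unsubstituted epoxide carbon, so the stereocentre (later C8) is untouched.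

Step 5
Reactants: 9 (S)-1-chloro-5-(trimethylsilyl)pent-4-yn-2-ol
Product: 11 (S)-6-(trimethylsilyl)hex-1-en-5-yn-3-ol, via silylpropargyl oxirane 10 (not isolated)
Conditions: Me3S+ I− (4 equiv), n-BuLi (3.9 equiv), THF, −20 °C; then 9, −20 °C → rt
Reagents that add atoms: trimethylsulfonium iodide, C[S+](C)C.[I-]
Why: The chlorohydrin closes to the epoxide, dimethylsulfonium methylide opens it at CH2, and the betaine eliminates Me2S (Corey–Chaykovsky-type epoxide-to-allylic-alcohol homologation) without touching the carbinol centre.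

Step 6
Reactants: 11 (S)-6-(trimethylsilyl)hex-1-en-5-yn-3-ol
Product: 12 tert-butyldimethyl{[(3S)-6-(trimethylsilyl)hex-1-en-5-yn-3-yl]oxy}silane
Conditions: TBSCl, imidazole, DMF, rt
Reagents that add atoms: tert-butyldimethylsilyl chloride, CC(C)(C)[Si](C)(C)Cl
Why: Standard silylation protects the alcohol against Me3Al and n-BuLi in step 8.

Step 7
Reactants: 12 tert-butyldimethyl{[(3S)-6-(trimethylsilyl)hex-1-en-5-yn-3-yl]oxy}silane
Product: 13 tert-butyl{[(3S)-hex-1-en-5-yn-3-yl]oxy}dimethylsilane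
Conditions: K2CO3 (cat.), MeOH, rt
Reagents that add atoms: none
Why: Base-catalysed methanolysis (protodesilylation) cleaves only the alkynyl carbon–silicon bond; the silyl ether is stable.

Step 8
Reactants: 13 tert-butyl{[(3S)-hex-1-en-5-yn-3-yl]oxy}dimethylsilane; 14 oxirane
Product: 16 (3E,6S)-6-[(tert-butyldimethylsilyl)oxy]-4-methylocta-3,7-dien-1-ol, via (E)-alkenyldimethylalane 15 (not isolated)
Conditions: Me3Al (2.5 equiv), Cp2ZrCl2 (0.25 equiv), CH2Cl2, 0 °C → rt; volatiles removed; THF/hexane, n-BuLi, −78 °C; then oxirane, −78 → 0 °C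
Reagents that add atoms: trimethylaluminium, C[Al](C)C
Why: Negishi zirconium-catalysed syn-carboalumination puts Me on the internal alkyne carbon and Al on the terminus, and the derived alanate opens oxirane with retention, fixing the E-trisubstituted C1(10) olefin.

Step 9
Reactants: 16 (3E,6S)-6-[(tert-butyldimethylsilyl)oxy]-4-methylocta-3,7-dien-1-ol
Product: 17 tert-butyl{[(3S,5E)-8-chloro-5-methylocta-1,5-dien-3-yl]oxy}dimethylsilane
Conditions: PPh3, N-chlorosuccinimide, CH2Cl2, 0 °C → rt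
Reagents that add atoms: N-chlorosuccinimide, O=C1CCC(=O)N1Cl
Why: Appel-type chlorination converts the primary alcohol by SN2 displacement of its oxyphosphonium salt; the chloride is inert in the following steps up to step 15.

Step 10
Reactants: 17 tert-butyl{[(3S,5E)-8-chloro-5-methylocta-1,5-dien-3-yl]oxy}dimethylsilane
Product: 18 (3S,5E)-8-chloro-5-methylocta-1,5-dien-3-ol
Conditions: Bu4NF, THF, 0 °C → rt
Reagents that add atoms: none
Why: Fluoride desilylation frees the allylic alcohol; the primary chloride is not displaced at this temperature.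

Step 11
Reactants: 18 (3S,5E)-8-chloro-5-methylocta-1,5-dien-3-ol; 19 2-(bromomethyl)acrylic acid
Product: 20 (3S,5E)-8-chloro-5-methylocta-1,5-dien-3-yl 2-(bromomethyl)prop-2-enoate
Conditions: DCC, DMAP (5 mol%), CH2Cl2, −10 → 0 °C
Reagents that add atoms: none
Why: Steglich esterification at oxygen with retention at C8; low DMAP loading and temperature avoid attack on the allylic bromide.

Step 12
Reactants: 20 (3S,5E)-8-chloro-5-methylocta-1,5-dien-3-yl 2-(bromomethyl)prop-2-enoate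
Product: 21 (5S)-3-(bromomethyl)-5-[(2E)-5-chloro-2-methylpent-2-en-1-yl]furan-2(5H)-one
Conditions: second-generation Grubbs catalyst (H2IMes)(PCy3)Cl2Ru=CHPh (5 mol%), CH2Cl2 (0.01 M), 40 °C
Reagents that add atoms: none
Why: Ring-closing metathesis between the vinyl group and the acrylate gives the five-membered butenolide; the trisubstituted chain olefin cannot form a viable ring and is untouched.

**Union and completion**

Step 13 (key step)
Reactants: 21 (5S)-3-(bromomethyl)-5-[(2E)-5-chloro-2-methylpent-2-en-1-yl]furan-2(5H)-one; 5 (Z)-3-iodo-4-[(4-methoxybenzyl)oxy]but-2-enal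
Product: 23 (4S,5S)-5-[(2E)-5-chloro-2-methylpent-2-en-1-yl]-4-[(1S,2Z)-1-hydroxy-3-iodo-4-[(4-methoxybenzyl)oxy]but-2-en-1-yl]-3-methylideneoxolan-2-one, via allylzinc bromide 22 (not isolated)
Conditions: Zn dust (3 equiv), 21 (1.3 equiv), THF/sat. aq NH4Cl (2:1), 0 °C → rt
Reagents that add atoms: none
Why: In this intermolecular Barbier carbonyl allylation the allylzinc adds through its γ-carbon (C7) in a chair Zimmerman–Traxler transition state, anti to the C8 side chain (trans lactone) and with the enal residue equatorial (C6–OH anti to C8 in the crotylation sense), which sets C7 and C6 as in the target and unveils the α-methylene lactone.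

Step 14
Reactants: 23 (Barbier adduct)
Product: 24 (4R,5S)-4-[(1S,2Z)-1-[(tert-butyldimethylsilyl)oxy]-3-iodo-4-[(4-methoxybenzyl)oxy]but-2-en-1-yl]-5-[(2E)-5-chloro-2-methylpent-2-en-1-yl]-3-methylideneoxolan-2-one
Conditions: TBSOTf, 2,6-lutidine, CH2Cl2, −78 → 0 °C
Reagents that add atoms: tert-butyldimethylsilyl trifluoromethanesulfonate, CC(C)(C)[Si](C)(C)OS(=O)(=O)C(F)(F)F
Why: Non-nucleophilic silylation caps the C6 hydroxyl (no translactonisation to O6, no quench of the organozinc later) without affecting the Michael acceptor.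

Step 15
Reactants: 24 (silyl ether, primary chloride)
Product: 25 (4R,5S)-4-[(1S,2Z)-1-[(tert-butyldimethylsilyl)oxy]-3-iodo-4-[(4-methoxybenzyl)oxy]but-2-en-1-yl]-5-[(2E)-5-iodo-2-methylpent-2-en-1-yl]-3-methylideneoxolan-2-one
Conditions: NaI (10 equiv), NaHCO3 (solid), 2-butanone, 70 °C, dark
Reagents that add atoms: sodium iodide, [Na+].[I-]
Why: Finkelstein SN2 exchange turns the primary chloride into the iodide needed for zinc insertion; the alkenyl iodide and stereocentres are not involved.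

Step 16
Reactants: 25 (alkyl iodide/alkenyl iodide)
Product: 27 (3aR,4R,5E,9E,11aS)-4-[(tert-butyldimethylsilyl)oxy]-6-{[(4-methoxybenzyl)oxy]methyl}-10-methyl-3-methylidene-3a,4,7,8,11,11a-hexahydrocyclodeca[b]furan-2(3H)-one, via alkylzinc iodide 26 (not isolated)
Conditions: Zn dust (activated with BrCH2CH2Br and Me3SiCl), THF/DMA (4:1), 35 °C; filtered solution added over 10 h to PdCl2(dppf) (10 mol%), THF, 45 °C, final 2 mM
Reagents that add atoms: none
Why: Intramolecular Negishi sp3–sp2 coupling: zinc inserts only into the primary carbon–iodine bond and palladium adds to the alkenyl iodide with retention, so the ring-cis C4=C5 olefin, the E-C1(10) olefin and the three stereocentres pass unchanged into the ten-membered ring.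

Step 17
Reactants: 27 (macrocyclic PMB ether)
Product: 28 (3aR,4R,5E,9E,11aS)-4-[(tert-butyldimethylsilyl)oxy]-6-(hydroxymethyl)-10-methyl-3-methylidene-3a,4,7,8,11,11a-hexahydrocyclodeca[b]furan-2(3H)-one
Conditions: DDQ (1.3 equiv), CH2Cl2/pH 7 phosphate buffer (10:1), 0 °C
Reagents that add atoms: none
Why: Oxidative cleavage of the electron-rich PMB ether under buffered conditions spares the silyl ether, the 1,5-diene and the methylene lactone.

Step 18
Reactants: 29 (tert-butyldimethylsilyloxy)acetaldehyde; 30 ethyl 2-(triphenylphosphoranylidene)propanoate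
Product: 31 ethyl (2E)-4-[(tert-butyldimethylsilyl)oxy]-2-methylbut-2-enoate
Conditions: CH2Cl2, rt
Reagents that add atoms: none
Why: Wittig olefination with a stabilised ylide gives the E-trisubstituted enoate (ester trans to the CH2O group).

Step 19
Reactants: 31 ethyl (2E)-4-[(tert-butyldimethylsilyl)oxy]-2-methylbut-2-enoate
Product: 32 (2E)-4-[(tert-butyldimethylsilyl)oxy]-2-methylbut-2-enoic acid
Conditions: LiOH·H2O, THF/MeOH/H2O (3:1:1), 0 °C → rt; then 0.5 M HCl to pH 4, 0 °C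
Reagents that add atoms: lithium hydroxide, [Li+].[OH-]
Why: Saponification of the ethyl ester; the primary silyl ether and the E-olefin survive cold hydroxide and a mildly acidic quench.

Step 20
Reactants: 28 (C15 alcohol); 32 (2E)-4-[(tert-butyldimethylsilyl)oxy]-2-methylbut-2-enoic acid
Product: 33 [(3aR,4R,5E,9E,11aS)-4-[(tert-butyldimethylsilyl)oxy]-10-methyl-3-methylidene-2-oxo-2,3,3a,4,7,8,11,11a-octahydrocyclodeca[b]furan-6-yl]methyl (2E)-4-[(tert-butyldimethylsilyl)oxy]-2-methylbut-2-enoate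
Conditions: DCC, DMAP (0.2 equiv), CH2Cl2, 0 °C → rt
Reagents that add atoms: none
Why: Steglich esterification of the only free (primary allylic) hydroxyl; C6–O is silylated, so no regiochemical issue arises.

Step 21
Reactants: 33 (bis-silyl ether)
Product: 34 [(3aS,4R,5E,9E,11aS)-4-hydroxy-10-methyl-3-methylidene-2-oxo-2,3,3a,4,7,8,11,11a-octahydrocyclodeca[b]furan-6-yl]methyl (2E)-4-hydroxy-2-methylbut-2-enoate (target)
Conditions: HF·pyridine, pyridine/THF, 0 °C → rt
Reagents that add atoms: none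
Why: Buffered fluoride desilylation removes both silyl ethers without base, so the allylic ester, the methylene lactone and the acid-sensitive 1,5-diene are preserved.

**Compound list**
1 | but-2-yne-1,4-diol | OCC#CCO | starting material
2 | 4-[(4-methoxybenzyl)oxy]but-2-yn-1-ol | OCC#CCOCc1ccc(OC)cc1 | intermediate
3 | cyclic sodium alkenylaluminate from 2 (Al on O1 and on the distal alkene carbon, two 2-methoxyethoxy ligands) | [Na+].COCCO[Al-]1(OCCOC)OCC=C1COCc2ccc(OC)cc2 | intermediate (not isolated)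
4 | (Z)-3-iodo-4-[(4-methoxybenzyl)oxy]but-2-en-1-ol | OC/C=C(\I)COCc1ccc(OC)cc1 | intermediate
5 | (Z)-3-iodo-4-[(4-methoxybenzyl)oxy]but-2-enal | O=C/C=C(\I)COCc1ccc(OC)cc1 | intermediate
6 | (S)-epichlorohydrin | ClC[C@@H]1CO1 | starting material
7 | ethynyltrimethylsilane | C#C[Si](C)(C)C | starting material
8 | lithium (trimethylsilyl)acetylide | [Li]C#C[Si](C)(C)C | intermediate (not isolated)
9 | (S)-1-chloro-5-(trimethylsilyl)pent-4-yn-2-ol | C[Si](C)(C)C#CC[C@H](O)CCl | intermediate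
10 | (S)-trimethyl[3-(oxiran-2-yl)prop-1-yn-1-yl]silane | C[Si](C)(C)C#CC[C@H]1CO1 | intermediate (not isolated)
11 | (S)-6-(trimethylsilyl)hex-1-en-5-yn-3-ol | C[Si](C)(C)C#CC[C@H](O)C=C | intermediate
12 | tert-butyldimethyl{[(3S)-6-(trimethylsilyl)hex-1-en-5-yn-3-yl]oxy}silane | C[Si](C)(C)C#CC[C@H](O[Si](C)(C)C(C)(C)C)C=C | intermediate
13 | tert-butyl{[(3S)-hex-1-en-5-yn-3-yl]oxy}dimethylsilane | C#CC[C@H](O[Si](C)(C)C(C)(C)C)C=C | intermediate
14 | oxirane | C1CO1 | starting material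
15 | dimethyl[(1E,4S)-4-[(tert-butyldimethylsilyl)oxy]-2-methylhexa-1,5-dien-1-yl]alane | C[Al](C)/C=C(C)/C[C@H](O[Si](C)(C)C(C)(C)C)C=C | intermediate (not isolated)
16 | (3E,6S)-6-[(tert-butyldimethylsilyl)oxy]-4-methylocta-3,7-dien-1-ol | OCC/C=C(C)/C[C@H](O[Si](C)(C)C(C)(C)C)C=C | intermediate
17 | tert-butyl{[(3S,5E)-8-chloro-5-methylocta-1,5-dien-3-yl]oxy}dimethylsilane | ClCC/C=C(C)/C[C@H](O[Si](C)(C)C(C)(C)C)C=C | intermediate
18 | (3S,5E)-8-chloro-5-methylocta-1,5-dien-3-ol | ClCC/C=C(C)/C[C@H](O)C=C | intermediate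
19 | 2-(bromomethyl)acrylic acid | OC(=O)C(=C)CBr | starting material
20 | (3S,5E)-8-chloro-5-methylocta-1,5-dien-3-yl 2-(bromomethyl)prop-2-enoate | ClCC/C=C(C)/C[C@H](OC(=O)C(=C)CBr)C=C | intermediate
21 | (5S)-3-(bromomethyl)-5-[(2E)-5-chloro-2-methylpent-2-en-1-yl]furan-2(5H)-one | BrCC1=C[C@H](C/C(C)=C/CCCl)OC1=O | intermediate
22 | {[(5S)-5-[(2E)-5-chloro-2-methylpent-2-en-1-yl]-2-oxo-2,5-dihydrofuran-3-yl]methyl}zinc bromide | Br[Zn]CC1=C[C@H](C/C(C)=C/CCCl)OC1=O | intermediate (not isolated)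
23 | (4S,5S)-5-[(2E)-5-chloro-2-methylpent-2-en-1-yl]-4-[(1S,2Z)-1-hydroxy-3-iodo-4-[(4-methoxybenzyl)oxy]but-2-en-1-yl]-3-methylideneoxolan-2-one | C=C1C(=O)O[C@@H](C/C(C)=C/CCCl)[C@@H]1[C@H](O)/C=C(\I)COCc2ccc(OC)cc2 | intermediate
24 | (4R,5S)-4-[(1S,2Z)-1-[(tert-butyldimethylsilyl)oxy]-3-iodo-4-[(4-methoxybenzyl)oxy]but-2-en-1-yl]-5-[(2E)-5-chloro-2-methylpent-2-en-1-yl]-3-methylideneoxolan-2-one | C=C1C(=O)O[C@@H](C/C(C)=C/CCCl)[C@@H]1[C@H](O[Si](C)(C)C(C)(C)C)/C=C(\I)COCc2ccc(OC)cc2 | intermediate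
25 | (4R,5S)-4-[(1S,2Z)-1-[(tert-butyldimethylsilyl)oxy]-3-iodo-4-[(4-methoxybenzyl)oxy]but-2-en-1-yl]-5-[(2E)-5-iodo-2-methylpent-2-en-1-yl]-3-methylideneoxolan-2-one | C=C1C(=O)O[C@@H](C/C(C)=C/CCI)[C@@H]1[C@H](O[Si](C)(C)C(C)(C)C)/C=C(\I)COCc2ccc(OC)cc2 | intermediate
26 | alkylzinc iodide of 25 (C–ZnI in place of the primary carbon–iodine bond) | C=C1C(=O)O[C@@H](C/C(C)=C/CC[Zn]I)[C@@H]1[C@H](O[Si](C)(C)C(C)(C)C)/C=C(\I)COCc2ccc(OC)cc2 | intermediate (not isolated)
27 | (3aR,4R,5E,9E,11aS)-4-[(tert-butyldimethylsilyl)oxy]-6-{[(4-methoxybenzyl)oxy]methyl}-10-methyl-3-methylidene-3a,4,7,8,11,11a-hexahydrocyclodeca[b]furan-2(3H)-one | C=C1C(=O)O[C@H]2C/C(C)=C/CC/C(COCc3ccc(OC)cc3)=C\[C@@H](O[Si](C)(C)C(C)(C)C)[C@H]12 | intermediate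
28 | (3aR,4R,5E,9E,11aS)-4-[(tert-butyldimethylsilyl)oxy]-6-(hydroxymethyl)-10-methyl-3-methylidene-3a,4,7,8,11,11a-hexahydrocyclodeca[b]furan-2(3H)-one | C=C1C(=O)O[C@H]2C/C(C)=C/CC/C(CO)=C\[C@@H](O[Si](C)(C)C(C)(C)C)[C@H]12 | intermediate
29 | (tert-butyldimethylsilyloxy)acetaldehyde | O=CCO[Si](C)(C)C(C)(C)C | starting material
30 | ethyl 2-(triphenylphosphoranylidene)propanoate | CCOC(=O)C(C)=P(c1ccccc1)(c1ccccc1)c1ccccc1 | starting material
31 | ethyl (2E)-4-[(tert-butyldimethylsilyl)oxy]-2-methylbut-2-enoate | CCOC(=O)/C(C)=C/CO[Si](C)(C)C(C)(C)C | intermediate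
32 | (2E)-4-[(tert-butyldimethylsilyl)oxy]-2-methylbut-2-enoic acid | OC(=O)/C(C)=C/CO[Si](C)(C)C(C)(C)C | intermediate
33 | [(3aR,4R,5E,9E,11aS)-4-[(tert-butyldimethylsilyl)oxy]-10-methyl-3-methylidene-2-oxo-2,3,3a,4,7,8,11,11a-octahydrocyclodeca[b]furan-6-yl]methyl (2E)-4-[(tert-butyldimethylsilyl)oxy]-2-methylbut-2-enoate | C=C1C(=O)O[C@H]2C/C(C)=C/CC/C(COC(=O)/C(C)=C/CO[Si](C)(C)C(C)(C)C)=C\[C@@H](O[Si](C)(C)C(C)(C)C)[C@H]12 | intermediate
34 | [(3aS,4R,5E,9E,11aS)-4-hydroxy-10-methyl-3-methylidene-2-oxo-2,3,3a,4,7,8,11,11a-octahydrocyclodeca[b]furan-6-yl]methyl (2E)-4-hydroxy-2-methylbut-2-enoate | C=C1C(=O)O[C@H]2C/C(C)=C/CC/C(COC(=O)/C(C)=C/CO)=C\[C@@H](O)[C@H]12 | target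

**Step count and risk**

Total: 21 steps (3 to enal 5, 9 to bromobutenolide 21, 2 to acid 32, 7 from the union onward). Longest linear sequence: 16 steps, from 6 to 34 (steps 4–17, 20, 21).

Most likely to fail, first: step 16. A ten-membered ring closed by alkylzinc/alkenyl iodide coupling has little precedent. Oligomerisation, protonation of the organozinc, or carbopalladation of the nearby methylene lactone by the alkenylpalladium could win. The fallback closes the ring at C1=C10 by olefin metathesis; it sets out from 6 and 4 and returns at 27.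
- Copper-catalysed opening of 6 with isopropenylmagnesium bromide (CuI cat., THF, −40 °C) gives (S)-1-chloro-4-methylpent-4-en-2-ol F1.
- The conditions of step 5 convert it into (S)-5-methylhexa-1,5-dien-3-ol F2.
- DCC esterification with 19 gives (S)-5-methylhexa-1,5-dien-3-yl 2-(bromomethyl)prop-2-enoate F3.
- Second-generation Grubbs catalyst closes it to (5S)-3-(bromomethyl)-5-(2-methylprop-2-en-1-yl)furan-2(5H)-one F4.
- In parallel, iodide 4 is cross-coupled with but-3-enylzinc bromide (PdCl2(dppf), THF, rt, retention) to (E)-3-{[(4-methoxybenzyl)oxy]methyl}hepta-2,6-dien-1-ol F5, and MnO2 gives (E)-3-{[(4-methoxybenzyl)oxy]methyl}hepta-2,6-dienal F6.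
- The zinc Barbier union of F4 and F6 under the conditions of step 13 gives (4S,5S)-4-[(1R,2E)-1-hydroxy-3-{[(4-methoxybenzyl)oxy]methyl}hepta-2,6-dien-1-yl]-3-methylidene-5-(2-methylprop-2-en-1-yl)oxolan-2-one F7.
- TBSOTf/2,6-lutidine gives its silyl ether (4R,5S)-4-[(1R,2E)-1-[(tert-butyldimethylsilyl)oxy]-3-{[(4-methoxybenzyl)oxy]methyl}hepta-2,6-dien-1-yl]-3-methylidene-5-(2-methylprop-2-en-1-yl)oxolan-2-one F8.
- Ring-closing metathesis of F8 (second-generation Grubbs catalyst, toluene, 80 °C, 1 mM) joins the butenyl and methallyl termini to give 27. The E/Z ratio at C1(10) is not predictable and the isomers would have to be separated.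

Second: step 13. The C6 selectivity with a β-iodoenal is unproven, and zinc or halide may attack the vinylogous acyl iodide. The fallback corrects C6 by SN2 inversion instead of relying on the allylation; it sets out from the same union of 21 and 5 and returns at 23.
- The unwanted carbinol epimer, (4S,5S)-5-[(2E)-5-chloro-2-methylpent-2-en-1-yl]-4-[(1R,2Z)-1-hydroxy-3-iodo-4-[(4-methoxybenzyl)oxy]but-2-en-1-yl]-3-methylideneoxolan-2-one F9, is separated.
- Mitsunobu reaction (chloroacetic acid, PPh3, DIAD, toluene, 0 °C) gives the inverted ester (4R,5S)-4-[(1S,2Z)-1-(chloroacetoxy)-3-iodo-4-[(4-methoxybenzyl)oxy]but-2-en-1-yl]-5-[(2E)-5-chloro-2-methylpent-2-en-1-yl]-3-methylideneoxolan-2-one F10.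
- Thiourea/NaHCO3 (EtOH/THF, rt) removes the chloroacetate without base strong enough to harm the lactone and returns 23.

Third: step 8. Opening of oxirane by the alkenylalanate often gives modest yields, and residual Me3Al consumes reagent. The fallback forms the C1–C2 bond by cross-coupling; it sets out from 13 and returns at 16.
- The same carboalumination quenched with iodine gives tert-butyl{[(3S,5E)-6-iodo-5-methylhexa-1,5-dien-3-yl]oxy}dimethylsilane F11.
- Palladium-catalysed coupling with the Reformatsky reagent BrZnCH2CO2Et (Pd2(dba)3, P(t-Bu)3, THF, rt) gives ethyl (3E,6S)-6-[(tert-butyldimethylsilyl)oxy]-4-methylocta-3,7-dienoate F12.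
- i-Bu2AlH (CH2Cl2, −78 → 0 °C) reduces F12 to 16.

**Further compounds**
F1 | step 16 | (S)-1-chloro-4-methylpent-4-en-2-ol | CC(=C)C[C@H](O)CCl
F2 | step 16 | (S)-5-methylhexa-1,5-dien-3-ol | CC(=C)C[C@H](O)C=C
F3 | step 16 | (S)-5-methylhexa-1,5-dien-3-yl 2-(bromomethyl)prop-2-enoate | CC(=C)C[C@H](OC(=O)C(=C)CBr)C=C
F4 | step 16 | (5S)-3-(bromomethyl)-5-(2-methylprop-2-en-1-yl)furan-2(5H)-one | BrCC1=C[C@H](CC(C)=C)OC1=O
F5 | step 16 | (E)-3-{[(4-methoxybenzyl)oxy]methyl}hepta-2,6-dien-1-ol | OC/C=C(\CCC=C)COCc1ccc(OC)cc1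
F6 | step 16 | (E)-3-{[(4-methoxybenzyl)oxy]methyl}hepta-2,6-dienal | O=C/C=C(\CCC=C)COCc1ccc(OC)cc1
F7 | step 16 | (4S,5S)-4-[(1R,2E)-1-hydroxy-3-{[(4-methoxybenzyl)oxy]methyl}hepta-2,6-dien-1-yl]-3-methylidene-5-(2-methylprop-2-en-1-yl)oxolan-2-one | C=C1C(=O)O[C@@H](CC(C)=C)[C@@H]1[C@H](O)/C=C(\CCC=C)COCc2ccc(OC)cc2
F8 | step 16 | (4R,5S)-4-[(1R,2E)-1-[(tert-butyldimethylsilyl)oxy]-3-{[(4-methoxybenzyl)oxy]methyl}hepta-2,6-dien-1-yl]-3-methylidene-5-(2-methylprop-2-en-1-yl)oxolan-2-one | C=C1C(=O)O[C@@H](CC(C)=C)[C@@H]1[C@H](O[Si](C)(C)C(C)(C)C)/C=C(\CCC=C)COCc2ccc(OC)cc2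
F9 | step 13 | (4S,5S)-5-[(2E)-5-chloro-2-methylpent-2-en-1-yl]-4-[(1R,2Z)-1-hydroxy-3-iodo-4-[(4-methoxybenzyl)oxy]but-2-en-1-yl]-3-methylideneoxolan-2-one | C=C1C(=O)O[C@@H](C/C(C)=C/CCCl)[C@@H]1[C@@H](O)/C=C(\I)COCc2ccc(OC)cc2
F10 | step 13 | (4R,5S)-4-[(1S,2Z)-1-(chloroacetoxy)-3-iodo-4-[(4-methoxybenzyl)oxy]but-2-en-1-yl]-5-[(2E)-5-chloro-2-methylpent-2-en-1-yl]-3-methylideneoxolan-2-one | C=C1C(=O)O[C@@H](C/C(C)=C/CCCl)[C@@H]1[C@H](OC(=O)CCl)/C=C(\I)COCc2ccc(OC)cc2
F11 | step 8 | tert-butyl{[(3S,5E)-6-iodo-5-methylhexa-1,5-dien-3-yl]oxy}dimethylsilane | I/C=C(C)/C[C@H](O[Si](C)(C)C(C)(C)C)C=C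
F12 | step 8 | ethyl (3E,6S)-6-[(tert-butyldimethylsilyl)oxy]-4-methylocta-3,7-dienoate | CCOC(=O)C/C=C(C)/C[C@H](O[Si](C)(C)C(C)(C)C)C=C
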